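**Strategy**

The depside is cut at its aryl ester into a ring A salicylic acid and a ring B phenol. Ring A is built, not bought: four contiguous ring A carbons, C6 (propyl), C1 (carboxyl), C2 (oxygen) and C3, are carried over from positions 6, 5, 4 and 3 of a benzyl 4-benzyloxy-6-propyl-2-pyrone-5-carboxylate, and C4 (with its OMe) plus C5 are delivered by 1,1-dimethoxyethene. One thermal operation, cycloaddition across pyrone C3/C6 followed by loss of CO2 and methanol, converts the lactone into the fully substituted benzoate, with the two ring A oxygens differentiated by origin. Hydrogenolysis, esterification with a ring B benzyl ester made from olivetol, and a last hydrogenolysis complete the route.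

Key step: step 4

Remark: the target has no stereocentre, so only regiochemistry has to be controlled; dibenzyl 3-oxopentanedioate is taken as a catalogue compound.

**Route**

Step 1
Reactants: 1 dibenzyl 3-oxopentanedioate; 2 butanoyl chloride
Product: 3 dibenzyl 2-butanoyl-3-oxopentanedioate
Conditions: MgCl2, pyridine, CH2Cl2, 0 °C; then 2 (1.0 equiv), 0 °C → rt; 1 M HCl work-up
Reagents that add atoms: none
Why: Rathke-type soft enolisation, in which the MgCl2 chelate of the β-keto ester is C-acylated by the acid chloride at one of the two equivalent methylenes, while the more acidic product stays chelated and so resists O-acylation and a second acylation.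

Step 2
Reactants: 3 dibenzyl 2-butanoyl-3-oxopentanedioate
Product: 4 benzyl 4-hydroxy-2-oxo-6-propyl-2H-pyran-5-carboxylate
Conditions: DBU (1.5 equiv), toluene, 80 °C; then 1 M HCl
Reagents that add atoms: none
Why: Enol lactonisation (6-exo-trig acyl substitution) of the butanoyl enolate oxygen onto the distal ester with loss of benzyl alcohol, the same closure that turns 3,5-dioxoalkanoates into 4-hydroxy-2-pyrones; it is the only six-membered lactone this skeleton can form, and any transesterification is degenerate.

Step 3
Reactants: 4 benzyl 4-hydroxy-2-oxo-6-propyl-2H-pyran-5-carboxylate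
Product: 5 benzyl 4-(benzyloxy)-2-oxo-6-propyl-2H-pyran-5-carboxylate
Conditions: BnOH, PPh3, DIAD, THF, 0 °C → rt
Reagents that add atoms: benzyl alcohol, OCc1ccccc1
Why: Mitsunobu alkylation, in which the strongly acidic vinylogous acid is alkylated on O4 by the benzyloxyphosphonium ion, a mode that with 4-hydroxy-2-pyranones gives 4-alkoxy-2-pyranones and not C3-alkylated or 2-alkoxy-4-pyranone isomers.

Step 4
Reactants: 5 benzyl 4-(benzyloxy)-2-oxo-6-propyl-2H-pyran-5-carboxylate; 6 1,1-dimethoxyethene
Product: 9 benzyl 2-(benzyloxy)-4-methoxy-6-propylbenzoate, via bicyclic lactone adduct 7 (not isolated), via cyclohexadiene ketal 8 (not isolated)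
Conditions: 6 (6 equiv), K2CO3 (trace), toluene, 120 °C, sealed tube
Reagents that add atoms: none
Why: Inverse-electron-demand Diels–Alder reaction in which the diene C3=C4–C5=C6 of the ester-activated pyranone is attacked by the electron-rich ketene acetal to give the 2-oxabicyclo[2.2.2]octenone 7, which should undergo cycloreversion with loss of CO2 to the cyclohexadiene ketal 8 and then eliminate methanol to the arene. The closest known reaction type is the benzannulation of alkyl coumalates and of 3-alkoxycarbonyl-2-pyranones with ketene acetals to alkoxybenzoates; the extra 4-alkoxy and 6-alkyl groups are expected to slow the addition, hence the excess dienophile, the base-protected medium and 120 °C. The carbocycle is closed by an intermolecular [4+2] cycloaddition that forms the C3–C4 and C5–C6 bonds of ring A in one event, not by cyclisation of a tethered chain. The two bridgehead stereocentres of 7 are transient and vanish on aromatisation, so no stereocontrol is required. The selectivity needed is regiochemical: the nucleophilic CH2 of the acetal must bond to pyranone C6 (the β-carbon of the C5 acrylate unit and the vinylogous terminus of the lactone carbonyl) and the acetal carbon to C3, a polarity that the 4-benzyloxy donor reinforces by raising the electron density at C3, so that OMe should end up para to the ester.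

Step 5
Reactants: 9 benzyl 2-(benzyloxy)-4-methoxy-6-propylbenzoate
Product: 10 2-hydroxy-4-methoxy-6-propylbenzoic acid
Conditions: H2 (1 atm), 10% Pd/C, EtOAc, rt
Reagents that add atoms: none
Why: Heterogeneous hydrogenolysis cleaves the benzyl ester and the aryl benzyl ether together, while the arene, the methyl ether and the propyl chain are inert.

Step 6
Reactants: 11 olivetol (5-pentylbenzene-1,3-diol)
Product: 13 2,4-dihydroxy-6-pentylbenzaldehyde, via aryl iminium chloride 12 (not isolated)
Conditions: POCl3, DMF, 0 °C → rt; then H2O, 50 °C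
Reagents that add atoms: N,N-dimethylformamide, CN(C)C=O; water, O
Why: Vilsmeier–Haack formylation, in which the chloroiminium ion substitutes the resorcinol para to one hydroxyl and ortho to the other (the position between the two hydroxyls is more hindered), and hydrolysis of iminium salt 12 releases the aldehyde.

Step 7
Reactants: 13 2,4-dihydroxy-6-pentylbenzaldehyde
Product: 15 4-(benzyloxy)-2-methoxy-6-pentylbenzaldehyde, via 4-(benzyloxy)-2-hydroxy-6-pentylbenzaldehyde 14 (not isolated)
Conditions: BnBr (1.0 equiv), KHCO3, KI (cat.), DMF, 50 °C; then K2CO3, MeI, 50 °C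
Reagents that add atoms: benzyl bromide, BrCc1ccccc1; iodomethane, CI
Why: Two-stage Williamson etherification, in which the weak base ionises only the para hydroxyl (the ortho hydroxyl is hydrogen-bonded to the aldehyde) so that benzyl bromide alkylates O4 alone, after which K2CO3 and excess MeI methylate the remaining chelated phenol.

Step 8
Reactants: 15 4-(benzyloxy)-2-methoxy-6-pentylbenzaldehyde
Product: 16 4-(benzyloxy)-2-methoxy-6-pentylbenzoic acid
Conditions: NaClO2, NaH2PO4, 2-methyl-2-butene, t-BuOH/H2O, rt
Reagents that add atoms: sodium chlorite, [Na+].[O-]Cl=O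
Why: Pinnick oxidation, in which chlorous acid converts the hindered aryl aldehyde into the acid while 2-methyl-2-butene traps the hypochlorous acid that would otherwise chlorinate the electron-rich ring.

Step 9
Reactants: 16 4-(benzyloxy)-2-methoxy-6-pentylbenzoic acid
Product: 17 4-hydroxy-2-methoxy-6-pentylbenzoic acid
Conditions: H2 (1 atm), 10% Pd/C, EtOAc/MeOH, rt
Reagents that add atoms: none
Why: Hydrogenolysis of the aryl benzyl ether, which leaves the carboxylic acid, the methyl ether and the pentyl chain untouched.

Step 10
Reactants: 17 4-hydroxy-2-methoxy-6-pentylbenzoic acid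
Product: 18 benzyl 4-hydroxy-2-methoxy-6-pentylbenzoate
Conditions: BnBr (1.05 equiv), KHCO3, DMF, rt
Reagents that add atoms: benzyl bromide, BrCc1ccccc1
Why: Chemoselective SN2 alkylation of the carboxylate, since bicarbonate deprotonates the carboxylic acid but not the phenol, which therefore stays free.

Step 11
Reactants: 10 2-hydroxy-4-methoxy-6-propylbenzoic acid; 18 benzyl 4-hydroxy-2-methoxy-6-pentylbenzoate
Product: 20 benzyl 4-[(2-hydroxy-4-methoxy-6-propylbenzoyl)oxy]-2-methoxy-6-pentylbenzoate, via aroyl trifluoroacetate 19 (not isolated)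
Conditions: (CF3CO)2O, toluene, rt; aq. NaHCO3 work-up
Reagents that add atoms: none
Why: Mixed-anhydride esterification of a phenol with trifluoroacetic anhydride, in which the hindered, electron-rich acid forms the aroyl trifluoroacetate 19 (an acylium source) that acylates the only free phenol of 18, while the hydrogen-bonded ortho hydroxyl of 10 is a poor nucleophile and any aryl trifluoroacetate is hydrolysed in the bicarbonate work-up.

Step 12
Reactants: 20 benzyl 4-[(2-hydroxy-4-methoxy-6-propylbenzoyl)oxy]-2-methoxy-6-pentylbenzoate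
Product: 21 4-[(2-hydroxy-4-methoxy-6-propylbenzoyl)oxy]-2-methoxy-6-pentylbenzoic acid
Conditions: H2 (1 atm), 10% Pd/C, EtOAc, rt
Reagents that add atoms: none
Why: Hydrogenolysis of the benzyl ester under neutral conditions, to which the aryl ester link of the depside, the phenol and the ethers are stable.

**Compound list**

1 | dibenzyl 3-oxopentanedioate | O=C(CC(=O)OCc1ccccc1)CC(=O)OCc1ccccc1 | starting material
2 | butanoyl chloride | CCCC(Cl)=O | starting material
3 | dibenzyl 2-butanoyl-3-oxopentanedioate (keto form drawn; the C2 methine is enolised and configurationally labile) | CCCC(=O)C(C(=O)OCc1ccccc1)C(=O)CC(=O)OCc1ccccc1 | intermediate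
4 | benzyl 4-hydroxy-2-oxo-6-propyl-2H-pyran-5-carboxylate | CCCC1=C(C(=O)OCc2ccccc2)C(O)=CC(=O)O1 | intermediate
5 | benzyl 4-(benzyloxy)-2-oxo-6-propyl-2H-pyran-5-carboxylate | CCCC1=C(C(=O)OCc2ccccc2)C(OCc2ccccc2)=CC(=O)O1 | intermediate
6 | 1,1-dimethoxyethene | C=C(OC)OC | starting material
7 | benzyl 5-(benzyloxy)-8,8-dimethoxy-3-oxo-1-propyl-2-oxabicyclo[2.2.2]oct-5-ene-6-carboxylate (racemic; the two bridgeheads are tied to each other by the bicycle, drawn without descriptors) | CCCC12CC(OC)(OC)C(C(=O)O1)C(OCc1ccccc1)=C2C(=O)OCc1ccccc1 | intermediate (not isolated)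
8 | benzyl 6-(benzyloxy)-4,4-dimethoxy-2-propylcyclohexa-1,5-diene-1-carboxylate | CCCC1=C(C(=O)OCc2ccccc2)C(OCc2ccccc2)=CC(OC)(OC)C1 | intermediate (not isolated)
9 | benzyl 2-(benzyloxy)-4-methoxy-6-propylbenzoate | CCCc1cc(OC)cc(OCc2ccccc2)c1C(=O)OCc1ccccc1 | intermediate
10 | 2-hydroxy-4-methoxy-6-propylbenzoic acid | CCCc1cc(OC)cc(O)c1C(=O)O | intermediate
11 | olivetol (5-pentylbenzene-1,3-diol) | CCCCCc1cc(O)cc(O)c1 | starting material
12 | (2,4-dihydroxy-6-pentylbenzylidene)dimethyliminium chloride | CCCCCc1cc(O)cc(O)c1C=[N+](C)C.[Cl-] | intermediate (not isolated)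
13 | 2,4-dihydroxy-6-pentylbenzaldehyde | CCCCCc1cc(O)cc(O)c1C=O | intermediate
14 | 4-(benzyloxy)-2-hydroxy-6-pentylbenzaldehyde | CCCCCc1cc(OCc2ccccc2)cc(O)c1C=O | intermediate (not isolated)
15 | 4-(benzyloxy)-2-methoxy-6-pentylbenzaldehyde | CCCCCc1cc(OCc2ccccc2)cc(OC)c1C=O | intermediate
16 | 4-(benzyloxy)-2-methoxy-6-pentylbenzoic acid | CCCCCc1cc(OCc2ccccc2)cc(OC)c1C(=O)O | intermediate
17 | 4-hydroxy-2-methoxy-6-pentylbenzoic acid | CCCCCc1cc(O)cc(OC)c1C(=O)O | intermediate
18 | benzyl 4-hydroxy-2-methoxy-6-pentylbenzoate | CCCCCc1cc(O)cc(OC)c1C(=O)OCc1ccccc1 | intermediate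
19 | 2-hydroxy-4-methoxy-6-propylbenzoic trifluoroacetic anhydride | CCCc1cc(OC)cc(O)c1C(=O)OC(=O)C(F)(F)F | intermediate (not isolated)
20 | benzyl 4-[(2-hydroxy-4-methoxy-6-propylbenzoyl)oxy]-2-methoxy-6-pentylbenzoate | CCCCCc1cc(OC(=O)c2c(O)cc(OC)cc2CCC)cc(OC)c1C(=O)OCc1ccccc1 | intermediate
21 | 4-[(2-hydroxy-4-methoxy-6-propylbenzoyl)oxy]-2-methoxy-6-pentylbenzoic acid | CCCCCc1cc(OC(=O)c2c(O)cc(OC)cc2CCC)cc(OC)c1C(=O)O | target

**Step count and risks**

Total steps: 12 (steps 1–5 for ring A, steps 6–10 for ring B, steps 11–12 for union and unmasking).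
Longest linear sequence: 7 steps (1–5, 11, 12; the olivetol branch 6–10, 11, 12 is equally long).

Steps most likely to fail:

1. Step 4. The 4-alkoxy donor and the 6-alkyl group may leave the diene too electron-rich and too hindered, so that the ketene acetal oligomerises before it adds. It may also add in conjugate fashion at C4 and expel benzyloxide instead of closing the bicycle. The fallback builds ring A by polyketide-type aromatisation instead of cycloaddition; it sets out from 2 and returns at 10. The dianion of the known reagent 2,2-dimethyl-6-(2-oxopropyl)-4H-1,3-dioxin-4-one (LDA, THF, −78 °C) is C-acylated at its terminal methyl by 2 to give 6-(2,4-dioxoheptyl)-2,2-dimethyl-4H-1,3-dioxin-4-one F1. Et3N in CH2Cl2 should trigger intramolecular aldol condensation and dehydration to 7-hydroxy-2,2-dimethyl-5-propyl-4H-1,3-benzodioxin-4-one F2. MeI and K2CO3 in acetone methylate its only phenol to 7-methoxy-2,2-dimethyl-5-propyl-4H-1,3-benzodioxin-4-one F3. KOH in aqueous DMSO followed by acidification opens the acetonide and delivers 10, which enters step 11.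

2. Step 11. The activated acid may acylate itself through its free ortho hydroxyl, or phenol 18 may be captured as its trifluoroacetate faster than it is aroylated, so that ester formation stalls. The fallback carries the ring A phenol protected through the coupling; it sets out from 9 and returns at 21. Saponification of the hindered benzyl ester (KOH, DMSO/H2O, 80 °C) leaves the benzyl ether intact and gives 2-(benzyloxy)-4-methoxy-6-propylbenzoic acid F4. Steglich coupling with 18 (DCC, cat. DMAP, CH2Cl2) gives benzyl 4-{[2-(benzyloxy)-4-methoxy-6-propylbenzoyl]oxy}-2-methoxy-6-pentylbenzoate F5. One hydrogenolysis (H2, 10% Pd/C, EtOAc) removes both benzyl groups and gives 21 directly.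

3. Step 3. The ambident pyranone anion may be alkylated at C3 or at the ring carbonyl oxygen instead of O4, or the Mitsunobu coupling may be sluggish at the hindered, hydrogen-bonded hydroxyl. The fallback differentiates the two ring A oxygens after the benzannulation instead of before it; it sets out from 4 and returns at 10. O-Methylation of 4 with the hard electrophile dimethyl sulfate (K2CO3, acetone) gives benzyl 4-methoxy-2-oxo-6-propyl-2H-pyran-5-carboxylate F6. Heating with 6 as in step 4 should pass through the bicyclic adduct benzyl 5,8,8-trimethoxy-3-oxo-1-propyl-2-oxabicyclo[2.2.2]oct-5-ene-6-carboxylate F7 and the diene ketal benzyl 4,4,6-trimethoxy-2-propylcyclohexa-1,5-diene-1-carboxylate F8 to benzyl 2,4-dimethoxy-6-propylbenzoate F9. BCl3 (CH2Cl2, −78 → 0 °C) removes only the methyl group ortho to the chelating ester carbonyl and gives benzyl 2-hydroxy-4-methoxy-6-propylbenzoate F10. Hydrogenolysis (H2, 10% Pd/C) then gives 10; any benzyl ester already opened by the Lewis acid converges on 10 as well.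

**Further compounds**

F1 | step 4 | 6-(2,4-dioxoheptyl)-2,2-dimethyl-4H-1,3-dioxin-4-one | CCCC(=O)CC(=O)CC1=CC(=O)OC(C)(C)O1
F2 | step 4 | 7-hydroxy-2,2-dimethyl-5-propyl-4H-1,3-benzodioxin-4-one | CCCc1cc(O)cc2OC(C)(C)OC(=O)c12
F3 | step 4 | 7-methoxy-2,2-dimethyl-5-propyl-4H-1,3-benzodioxin-4-one | CCCc1cc(OC)cc2OC(C)(C)OC(=O)c12
F4 | step 11 | 2-(benzyloxy)-4-methoxy-6-propylbenzoic acid | CCCc1cc(OC)cc(OCc2ccccc2)c1C(=O)O
F5 | step 11 | benzyl 4-{[2-(benzyloxy)-4-methoxy-6-propylbenzoyl]oxy}-2-methoxy-6-pentylbenzoate | CCCCCc1cc(OC(=O)c2c(OCc3ccccc3)cc(OC)cc2CCC)cc(OC)c1C(=O)OCc1ccccc1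
F6 | step 3 | benzyl 4-methoxy-2-oxo-6-propyl-2H-pyran-5-carboxylate | CCCC1=C(C(=O)OCc2ccccc2)C(OC)=CC(=O)O1
F7 | step 3 | benzyl 5,8,8-trimethoxy-3-oxo-1-propyl-2-oxabicyclo[2.2.2]oct-5-ene-6-carboxylate (racemic, not isolated) | CCCC12CC(OC)(OC)C(C(=O)O1)C(OC)=C2C(=O)OCc1ccccc1
F8 | step 3 | benzyl 4,4,6-trimethoxy-2-propylcyclohexa-1,5-diene-1-carboxylate (not isolated) | CCCC1=C(C(=O)OCc2ccccc2)C(OC)=CC(OC)(OC)C1
F9 | step 3 | benzyl 2,4-dimethoxy-6-propylbenzoate | CCCc1cc(OC)cc(OC)c1C(=O)OCc1ccccc1
F10 | step 3 | benzyl 2-hydroxy-4-methoxy-6-propylbenzoate | CCCc1cc(OC)cc(O)c1C(=O)OCc1ccccc1
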